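The meeting opened on a ratio: the second exchange constant over the first, 0.88 M⁻¹ min⁻¹ over 1.8 M⁻¹ min⁻¹, which gives 0.489, the selectivity factor of this ladder.

| setting | north-east | west | south-west | east | south |
|---|---|---|---|---|---|
| starting complex | 0.014 M | 0.014 M | 0.014 M (fed, over 10 h) | 0.014 M | 0.014 M |
| incoming ligand | 8.40 mM (fed, over 2.5 h) | 8.40 mM | 8.40 mM | 8.40 mM (fed, over 10 h) | 8.40 mM (in portions, 5, over 10 h) |
| temperature | 90 °C | 90 °C | 90 °C |  | 90 °C |
| time | 12 h | 12 h | 12 h | 12 h | 12 h |
| remark | all else is in the flask from the start; the feed brings no volume worth counting | everything together at the start | all else is in the flask from the start; the feed brings no volume worth counting | the addition at 70 °C, then warmed to 90 °C; the feed brings no volume worth counting | first portion at the start, last at 10 h |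

* which flask leads in amount of complex with two exchanged, in percent of the starting complex charged ("all alike" within 1.5 percentage points) (north-east / west / south-west / east / south / all alike)
* how much complex with two exchanged is there at the end, in percent of the starting complex charged: north-east
* how much complex with two exchanged is there at the end, in percent of the starting complex charged: west
* how much complex with two exchanged is there at the end, in percent of the starting complex charged: south-west
* how much complex with two exchanged is there at the end, in percent of the starting complex charged: east
* how much complex with two exchanged is there at the end, in percent of the starting complex charged: south

- the constants hold at 90 °C; other temperatures follow from the activation energies and enthalpies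

    starting complex + incoming ligand → leaving ligand + complex with one exchanged (k1 = 1.8 M⁻¹ min⁻¹, Ea1 = 82.0 kJ mol⁻¹)
    complex with one exchanged + incoming ligand → leaving ligand + complex with two exchanged (k2 = 0.88 M⁻¹ min⁻¹, Ea2 = 75.0 kJ mol⁻¹)
    complex with two exchanged + incoming ligand ⇌ leaving ligand + complex with three exchanged (K3 = 1.0, k3 = 1.1 M⁻¹ min⁻¹, Ea3 = 51.0 kJ mol⁻¹, ΔH3 = −90.0 kJ mol⁻¹)
    complex with two exchanged ⇌ isomer of the product (K4 = 0.15, k4 = 0.062 min⁻¹, Ea4 = 116 kJ mol⁻¹, ΔH4 = −33.0 kJ mol⁻¹)
    (constants at 90 °C)

The chair recalled that the incoming ligand is the limiting reagent, 8.40 mM against 0.014 M, so the question was how much of it goes into a second exchange.

Anna argued that both exchanges run in proportion to [incoming ligand], which therefore cancels when one rate is divided by the other. The second exchange then runs at 0.489 times [complex with one exchanged]/[starting complex] times the rate of the first. She integrated this over the ligand spent, counting the spent ligand as complex with one exchanged and holding the starting complex at a fixed amount. The pool of complex with two exchanged plus its isomer then came to the ratio times the square of the ligand charge, divided by two and by that amount. For west, she said, the amount is the whole charge of starting complex.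

Bo objected that south-west has no such amount: its starting complex arrives over 10 h. He integrated the ligand's loss under steady arrival: [starting complex], its own loss set aside, grows with time, and [incoming ligand] falls as a bell curve of width 3.64 h, the square root of two times the feed time over the first constant and the charge. That width is shorter than the feed. What has arrived by then, 0.005092 M, is the met charge, and the closed integral comes close to Anna's form with this in the denominator.

Carla added that in south-west the isomer step, both ways together, relaxes with a half-life of 1.46 min, short against 12 h, so the pool splits by 0.15, leaving 87.0% of it as complex with two exchanged.

The minutes record 7.65% for west, the same for north-east, and 21.0% for south-west. Bo called the last figure high: it counts every spent ligand as complex with one exchanged. South and east were not reckoned.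

The forecast named south-west as leader, with 7.3% for north-east, 7.3% for west, 13% for south-west, below my figure, 6.9% for east and 7.2% for south, holding that “Feeding the starting complex instead exposes its early portions to excess ligand”.

The simulation puts south-west ahead, with 7.70% in north-east, 7.71% in west, 13.6% in south-west, 6.78% in east and 6.96% in south.

South-west stands below my reckoned 21.0%, and holds 27.4% of complex with one exchanged at 12.0 h, against the 60.0% of the starting complex charged that the reckoning counted there. The neighbour of south-west charged with 0.0021 M of incoming ligand keeps the met charge of 0.00509 M, whose width holds no ligand term. The same reckoning gives it 1.32%. That neighbour ends with 86.5% of starting complex, 12.1% of complex with one exchanged and 1.18% of complex with two exchanged.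

The numbers were drawn at random within sensible limits; the flask was simulated.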